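**Retrosynthetic overview**

1. The route rests on one feature of the chromone: O1 sits on aromatic C8a, which lies between C4a (carrying the C4 carbonyl) and C8 (OMe). Ring A can therefore enter as a 2,4,5-trimethoxyphenyl ketone whose only ortho C–H is the future C8a, and O1 is supplied by the second carbonyl of a 1,3-diketone.
2. Target 14 ⇐ flavone 13 (BCl3 removes both benzyl ethers and the peri 5-O-methyl) ⇐ diketone 12 by anodic dehydrogenative O1–C8a closure. The pyranone (ring C) is the only ring formed; rings A and B are bought as arenes.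
3. 12 ⇐ C-aroylation of the lithium enolate of α-benzyloxy ketone 6 with aroyl chloride 10 (this bond becomes C2–C3).
4. 6 ⇐ 2,4,5-trimethoxyphenyllithium (from 1,2,4-trimethoxybenzene 1 via bromide 2) and Weinreb amide 4. This replaces a Lewis-acid Friedel–Crafts acylation, which would endanger the benzyl ether and the ortho methoxy group. 10 ⇐ 2-hydroxy-4-methoxybenzoic acid 7.

Key step: step 8

Remark: the target has no stereocentre, so there is no enantiomer to select; the only stereocentre on the way (C2 of diketone 12) is racemic, enolisable and is removed in step 8.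

**Route**

Step 1
Reactants: 1 1,2,4-trimethoxybenzene
Product: 2 1-bromo-2,4,5-trimethoxybenzene
Conditions: NBS (1.0 equiv), MeCN, 0 °C → rt
Reagents that add atoms: N-bromosuccinimide, O=C1CCC(=O)N1Br
Why: Electrophilic aromatic bromination should occur at C5, the position para to the 2-methoxy and ortho to the 4-methoxy group, which is the most activated and least hindered site.

Step 2
Reactants: 3 benzyloxyacetyl chloride
Product: 4 2-(benzyloxy)-N-methoxy-N-methylacetamide
Conditions: MeNH(OMe)·HCl, Et3N (2.2 equiv), CH2Cl2, 0 °C → rt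
Reagents that add atoms: N,O-dimethylhydroxylamine hydrochloride, CNOC.Cl
Why: N-Acylation of the hydroxylamine by the acid chloride (Weinreb amide formation) is straightforward and leaves the benzyl ether untouched.

Step 3
Reactants: 2 1-bromo-2,4,5-trimethoxybenzene; 4 2-(benzyloxy)-N-methoxy-N-methylacetamide
Product: 6 2-(benzyloxy)-1-(2,4,5-trimethoxyphenyl)ethan-1-one, via aryllithium 5 (not isolated)
Conditions: n-BuLi, THF, −78 °C; then 4, −78 → 0 °C; aq. NH4Cl
Reagents that add atoms: none
Why: Bromine–lithium exchange followed by the Weinreb ketone synthesis should stop at the ketone, because the chelated tetrahedral adduct survives until the quench and no Lewis acid meets the benzyl ether or the methoxy groups.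

Step 4
Reactants: 7 2-hydroxy-4-methoxybenzoic acid
Product: 8 benzyl 2-(benzyloxy)-4-methoxybenzoate
Conditions: BnBr (2.5 equiv), K2CO3, DMF, 60 °C
Reagents that add atoms: benzyl bromide, BrCc1ccccc1
Why: Williamson O-alkylation of the phenoxide and of the carboxylate with benzyl bromide should give the benzyl ether and benzyl ester in one operation.

Step 5
Reactants: 8 benzyl 2-(benzyloxy)-4-methoxybenzoate
Product: 9 2-(benzyloxy)-4-methoxybenzoic acid
Conditions: NaOH, THF/MeOH/H2O, reflux; then aq. HCl
Reagents that add atoms: sodium hydroxide, [Na+].[OH-]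
Why: Saponification cleaves the benzyl ester by acyl–oxygen fission, while the aryl benzyl ether is inert to hydroxide.

Step 6
Reactants: 9 2-(benzyloxy)-4-methoxybenzoic acid
Product: 10 2-(benzyloxy)-4-methoxybenzoyl chloride
Conditions: (COCl)2, cat. DMF, CH2Cl2, 0 °C → rt; used crude
Reagents that add atoms: oxalyl chloride, ClC(=O)C(=O)Cl
Why: Acid chloride formation through the Vilsmeier-type chloroiminium species runs under mild conditions that an aryl benzyl ether tolerates.

Step 7
Reactants: 6 2-(benzyloxy)-1-(2,4,5-trimethoxyphenyl)ethan-1-one; 10 2-(benzyloxy)-4-methoxybenzoyl chloride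
Product: 12 2-(benzyloxy)-1-[2-(benzyloxy)-4-methoxyphenyl]-3-(2,4,5-trimethoxyphenyl)propane-1,3-dione (racemic), via lithium enolate 11 (not isolated)
Conditions: LiHMDS (2.2 equiv), THF, −78 °C; then 10, −78 → 0 °C; aq. NH4Cl
Reagents that add atoms: none
Why: Claisen-type C-acylation of the preformed chelated Z-lithium enolate by the aroyl chloride should give the 1,3-diketone, the second equivalent of base holding the more acidic product as its lithium diketonate so that it is not acylated again.

Step 8
Reactants: 12 2-(benzyloxy)-1-[2-(benzyloxy)-4-methoxyphenyl]-3-(2,4,5-trimethoxyphenyl)propane-1,3-dione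
Product: 13 3-(benzyloxy)-2-[2-(benzyloxy)-4-methoxyphenyl]-5,7,8-trimethoxy-4H-chromen-4-one
Conditions: graphite(+)|Pt(−), undivided cell, constant current (5 mA cm−2, ca. 2.2 F mol−1), n-Bu4NPF6 (0.1 M), 2,6-lutidine (2 equiv), HFIP/CH2Cl2 (4:1), rt
Reagents that add atoms: none
Why: Proposed new method: anodic oxidation in HFIP should convert the 2,4,5-trimethoxyaroyl ring, the most electron-rich π system of 12, into its radical cation, whose free ortho carbon (the future C8a) is attacked by the oxygen of the ring-B-side carbonyl or enol; the cyclohexadienyl radical (spin on C8 beside a methoxy group and on C4a) gives up a second electron, loss of the C8a and C3 protons restores the arene and forms the enone, and HFIP is reduced to H2 at the cathode. The closest known reaction type is the anodic dehydrogenative C–H/O–H cyclisation, as in the lactonisation of biaryl-2-carboxylic acids and the closure of anilides to benzoxazoles, but a 1,3-diketone oxygen has not been closed onto an arene C–H to give a 4-pyranone. The pyranone ring (O1, C2, C3, C4, C4a, C8a) closes in the 6-endo-trig mode, since the attacked C4a–C8a π bond ends up inside the new ring. No stereocentre is formed, and the racemic centre of 12 becomes sp2 C3. The step needs oxidation of ring A in preference to ring B, the benzyl ethers and the diketone C–H, and bond formation at C8a–H only: the first is secured by the lower potential of the trioxygenated ring in a buffered, non-nucleophilic medium, the second by the acyl group having a single ortho C–H (flanked by the C8 methoxy group), by capture at the methoxy-bearing ortho carbon being reversible because no proton can be lost there, and by the only ortho C–H of ring B lying meta to both of its oxygen substituents. Limiting the charge should protect flavone 13, whose ring A is conjugated with a coplanar, HFIP-bonded pyranone carbonyl and should therefore be harder to oxidise than 12.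

Step 9
Reactants: 13 3-(benzyloxy)-2-[2-(benzyloxy)-4-methoxyphenyl]-5,7,8-trimethoxy-4H-chromen-4-one
Product: 14 3,5-dihydroxy-2-(2-hydroxy-4-methoxyphenyl)-7,8-dimethoxy-4H-chromen-4-one (3,5,2'-trihydroxy-7,8,4'-trimethoxyflavone)
Conditions: BCl3 (excess, 1 M in CH2Cl2), pentamethylbenzene, CH2Cl2, −78 → 0 °C; then H2O
Reagents that add atoms: none
Why: Lewis-acid ether cleavage: BCl3 should ionise both benzyl ethers (the benzyl cations being trapped by pentamethylbenzene in a Friedel–Crafts alkylation) and, held in a six-membered chelate with the C4 carbonyl, cleave only the peri 5-methoxy group, leaving the 7-, 8- and 4'-methyl ethers.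

**Compound list**

1 | 1,2,4-trimethoxybenzene | COc1ccc(OC)c(OC)c1 | starting material
2 | 1-bromo-2,4,5-trimethoxybenzene | COc1cc(OC)c(OC)cc1Br | intermediate
3 | benzyloxyacetyl chloride | O=C(Cl)COCc1ccccc1 | starting material
4 | 2-(benzyloxy)-N-methoxy-N-methylacetamide | CON(C)C(=O)COCc1ccccc1 | intermediate
5 | (2,4,5-trimethoxyphenyl)lithium (not isolated) | [Li]c1cc(OC)c(OC)cc1OC | intermediate
6 | 2-(benzyloxy)-1-(2,4,5-trimethoxyphenyl)ethan-1-one | COc1cc(OC)c(C(=O)COCc2ccccc2)cc1OC | intermediate
7 | 2-hydroxy-4-methoxybenzoic acid | COc1ccc(C(=O)O)c(O)c1 | starting material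
8 | benzyl 2-(benzyloxy)-4-methoxybenzoate | COc1ccc(C(=O)OCc2ccccc2)c(OCc2ccccc2)c1 | intermediate
9 | 2-(benzyloxy)-4-methoxybenzoic acid | COc1ccc(C(=O)O)c(OCc2ccccc2)c1 | intermediate
10 | 2-(benzyloxy)-4-methoxybenzoyl chloride | COc1ccc(C(=O)Cl)c(OCc2ccccc2)c1 | intermediate
11 | lithium (Z)-2-(benzyloxy)-1-(2,4,5-trimethoxyphenyl)ethen-1-olate (not isolated) | [Li+].[O-]/C(=C\OCc1ccccc1)c1cc(OC)c(OC)cc1OC | intermediate
12 | 2-(benzyloxy)-1-[2-(benzyloxy)-4-methoxyphenyl]-3-(2,4,5-trimethoxyphenyl)propane-1,3-dione (racemic) | COc1ccc(C(=O)C(OCc2ccccc2)C(=O)c2cc(OC)c(OC)cc2OC)c(OCc2ccccc2)c1 | intermediate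
13 | 3-(benzyloxy)-2-[2-(benzyloxy)-4-methoxyphenyl]-5,7,8-trimethoxy-4H-chromen-4-one | COc1ccc(-c2oc3c(OC)c(OC)cc(OC)c3c(=O)c2OCc2ccccc2)c(OCc2ccccc2)c1 | intermediate
14 | 3,5-dihydroxy-2-(2-hydroxy-4-methoxyphenyl)-7,8-dimethoxy-4H-chromen-4-one (achiral) | COc1ccc(-c2oc3c(OC)c(OC)cc(O)c3c(=O)c2O)c(O)c1 | target

**Step count**

Total: 9 steps. Longest linear sequence: 6 steps (7 → 8 → 9 → 10 → 12 → 13 → 14; steps 4, 5, 6, 7, 8, 9).

**Steps most likely to fail**

Step 8 (the proposed new method). The ring closure may be diverted in several ways: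
- capture of the radical cation at the methoxy-bearing ortho carbon instead of the C–H carbon;
- oxidation at the diketone carbon, with oxygenation there or loss of the 3-O-benzyl group;
- further oxidation or coupling of the electron-rich flavone at the anode.

The fallback uses known chemistry and takes O1 from a phenol instead of a C–H bond. It sets out from acid chloride 10 and comes back to the route at 14. Purchased 1-(2-hydroxy-3,4,6-trimethoxyphenyl)ethan-1-one F1 would be O-acylated with 10 (pyridine, DMAP, CH2Cl2) to 2-acetyl-3,5,6-trimethoxyphenyl 2-(benzyloxy)-4-methoxybenzoate F2. Baker–Venkataraman rearrangement (KOH, pyridine, 50 °C) should give 1-[2-(benzyloxy)-4-methoxyphenyl]-3-(2-hydroxy-3,4,6-trimethoxyphenyl)propane-1,3-dione F3. Cyclodehydration (p-TsOH, toluene, reflux) should give 2-[2-(benzyloxy)-4-methoxyphenyl]-5,7,8-trimethoxy-4H-chromen-4-one F4. Epoxidation with dimethyldioxirane (acetone/CH2Cl2, 0 °C) should give the racemic 2,3-epoxide of F4 F5, and acid-catalysed opening (cat. p-TsOH) should isomerise it to 2-[2-(benzyloxy)-4-methoxyphenyl]-3-hydroxy-5,7,8-trimethoxy-4H-chromen-4-one F6. Under the conditions of step 9, F6 should lose its benzyl group and its 5-O-methyl group to give 14.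

Step 7. The enolate may be acylated on oxygen, the product may be acylated twice, or the hindered 2-alkoxy diketone may suffer retro-Claisen cleavage during work-up. The fallback builds the C2–C3 bond by aldol addition and adjusts the oxidation level afterwards. It sets out from ketone 6 and acid chloride 10 and comes back at 12. Reduction of 10 with LiAlH(Ot-Bu)3 (THF, −78 °C) should give 2-(benzyloxy)-4-methoxybenzaldehyde F7. Addition of lithium enolate 11 (from 6, LiHMDS, THF, −78 °C) to F7 should give 2-(benzyloxy)-3-[2-(benzyloxy)-4-methoxyphenyl]-3-hydroxy-1-(2,4,5-trimethoxyphenyl)propan-1-one F8 as a mixture of racemic diastereomers, which does not matter. Dess–Martin oxidation (NaHCO3, CH2Cl2) should then give 12.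

Step 9. Ether cleavage may go too far (loss of the 7- or 8-methyl ether), benzyl cations may alkylate the electron-rich rings, or the acid may open and reclose the 5-hydroxy-7,8-dioxygenated chromone to its isomer. The fallback separates the two deprotections. It sets out from 13 and comes back at 14. Hydrogenolysis (H2, Pd/C, EtOAc/THF, rt) should give 3-hydroxy-2-(2-hydroxy-4-methoxyphenyl)-5,7,8-trimethoxy-4H-chromen-4-one F9. Chelation-controlled mono-demethylation of the 5-methoxy group (AlCl3, MeCN, rt to 50 °C) should then give 14.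

**Further compounds**

F1 | step 8 | 1-(2-hydroxy-3,4,6-trimethoxyphenyl)ethan-1-one (purchased) | CC(=O)c1c(O)c(OC)c(OC)cc1OC
F2 | step 8 | 2-acetyl-3,5,6-trimethoxyphenyl 2-(benzyloxy)-4-methoxybenzoate | CC(=O)c1c(OC)cc(OC)c(OC)c1OC(=O)c1ccc(OC)cc1OCc1ccccc1
F3 | step 8 | 1-[2-(benzyloxy)-4-methoxyphenyl]-3-(2-hydroxy-3,4,6-trimethoxyphenyl)propane-1,3-dione | COc1ccc(C(=O)CC(=O)c2c(O)c(OC)c(OC)cc2OC)c(OCc2ccccc2)c1
F4 | step 8 | 2-[2-(benzyloxy)-4-methoxyphenyl]-5,7,8-trimethoxy-4H-chromen-4-one | COc1ccc(-c2cc(=O)c3c(OC)cc(OC)c(OC)c3o2)c(OCc2ccccc2)c1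
F5 | step 8 | 2,3-epoxide of F4 (2,3-epoxy-2'-(benzyloxy)-5,7,8,4'-tetramethoxyflavanone, racemic, cis-fused) | COc1ccc(C23Oc4c(OC)c(OC)cc(OC)c4C(=O)C2O3)c(OCc2ccccc2)c1
F6 | step 8 | 2-[2-(benzyloxy)-4-methoxyphenyl]-3-hydroxy-5,7,8-trimethoxy-4H-chromen-4-one | COc1ccc(-c2oc3c(OC)c(OC)cc(OC)c3c(=O)c2O)c(OCc2ccccc2)c1
F7 | step 7 | 2-(benzyloxy)-4-methoxybenzaldehyde | COc1ccc(C=O)c(OCc2ccccc2)c1
F8 | step 7 | 2-(benzyloxy)-3-[2-(benzyloxy)-4-methoxyphenyl]-3-hydroxy-1-(2,4,5-trimethoxyphenyl)propan-1-one (racemic diastereomer mixture) | COc1ccc(C(O)C(OCc2ccccc2)C(=O)c2cc(OC)c(OC)cc2OC)c(OCc2ccccc2)c1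
F9 | step 9 | 3-hydroxy-2-(2-hydroxy-4-methoxyphenyl)-5,7,8-trimethoxy-4H-chromen-4-one | COc1ccc(-c2oc3c(OC)c(OC)cc(OC)c3c(=O)c2O)c(O)c1
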